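**Early readings.** The gamma run, read at 0.200 h and 0.500 h, held the flask's charge of starting material, and its target rose 2.91-fold while the time rose 2.50-fold. So I took target to breed target, with net rate c(target)·(k·c(starting material) − L), where L is its first-order loss. The flask has more protic impurity than gamma, 5.00 mM against 2.5 mM, which I set aside.

| flask | starting material | protic impurity | remark | time |
|---|---|---|---|---|
| epsilon | 0.35 M | 5 mM | run made earlier |  |
| delta | 0.55 M | 5 mM | run made earlier |  |
| gamma | 0.25 M | 2.5 mM | run made earlier |  |
| flask | 0.25 M | 5.00 mM |  | 15 h |

| run | time / h | target / % |
|---|---|---|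
| epsilon | 0.200 | 6.0 |
| epsilon | 0.500 | 23.6 |
| epsilon | 1.50 | 3.1 |
| epsilon | 4.00 | 0.2 |
| epsilon | 12.0 | 0 |
| delta | 0.200 | 11.4 |
| delta | 0.500 | 37.4 |
| delta | 1.50 | 0.1 |
| delta | 4.00 | 0 |
| delta | 12.0 | 0 |
| gamma | 0.200 | 4.4 |
| gamma | 0.500 | 12.8 |
| gamma | 1.50 | 5.5 |
| gamma | 4.00 | 0.7 |
| gamma | 12.0 | 0.3 |

(scatter of a reading: 0.3 percentage points)



**Frozen charge.** Over that stretch I froze c(starting material) at its charge, a pseudo-first-order view, and read the net growth constant g = 3.56 /h.

**Own loss.** The delta run fell from 37.4% at 0.500 h to 0.1% at 1.50 h. I read that fall as L = 5.92 /h, a rough value, since the last reading lies inside its scatter.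

**Critical concentration.** Since k·c(starting material) equals g + L at the charge, I reckoned c* = c(starting material)·L/(g + L) = 0.156 M, the critical concentration, at which the net rate of my rate law is zero. So I expected the flask's target to peak when its starting material had fallen to about 62.5% of the charge.

* time up to 15 h at which target stands highest
* the amount of target, in percent of the starting material charged, at that time

**The forecast.** The forecast, made from these runs, expected the flask to peak at 0.6 h with 16%, and said: “The sparse sampling leaves this uncertain.”

**The result.** The flask's target stood highest at 0.765 h, with 16.3%, so the peak came later than forecast. Its starting material then stood at 50.8% of the charge, or 0.127 M, which is less than my c* of 0.156 M.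

    starting material + target → 2 target (k = 0.550 /M/min)
    starting material → target (k = 0.00230 /min)
    target → over-reaction product (k = 0.0770 /min)
    starting material + protic impurity → quenched substrate (k = 16.0 /M/min)

**Second flask.** A neighbour flask, otherwise like this one, was charged with 0.062 M of starting material, less than c* from the start, so I reckoned that its target would show no net breeding. Its computed best was 3.55% of its charge, lower than this flask's 16.3%.

(Readings and results are simulated from invented constants; the scatter is artificial.)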